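## Retrosynthetic overview

1. Both esters go on late (C9 acetate, C11 propanoate) and the C21 hydroxyl is unmasked last.
2. C8–C9: anti-selective vinylogous (lateral) Mukaiyama aldol of the silyl dienol ether of 2,6-diethyl-3,5-dimethyl-4-pyranone (ring B) with a C9 aldehyde.
3. C10–C11: chiral phosphoramide/SiCl4-catalysed anti aldol of a propanoate silyl ketene acetal with the ring A (E)-enal.
4. C13–C14 and C20–C21: two catalytic asymmetric lateral aldols on the same pyranone (ring A), first with propanal (first stereocentres, from achiral materials), then with 3-ethoxy-2-methylacrolein (addition, then loss of ethanol to the enal).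
5. Ring order: only one ring-forming event. The 4-pyranone is condensed once from pentan-3-one and two equivalents of propanoic acid and used twice, as ring A (elaborated first) and as ring B (attached last).

Assumption: the (R,R)-bisphosphoramide is taken to deliver nucleophiles to the Re face of the SiCl3-bound aldehyde; if the sense proves opposite, the two catalyst enantiomers are exchanged in steps 3, 5, 7 and 11.

Catalyst: "bisphosphoramide" is the dimeric phosphoramide built from two P(=O)N3 units. Each phosphorus carries the two N-methyl nitrogens of one N,N'-dimethyl-1,1'-binaphthyl-2,2'-diamine and one exocyclic N-methyl nitrogen. The two exocyclic nitrogens are joined by a pentane-1,5-diyl chain. DTBMP is 2,6-di-tert-butyl-4-methylpyridine.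

Chain numbering used in the text: ring B (6-ethyl-3,5-dimethyl-4-oxo-4H-pyran-2-yl)–C8H(CH3)–C9H(O)–C10H(CH3)–C11H(O)–C12(CH3)=C13H–C14H(CH3)–ring A (3,5-dimethyl-4-oxo-4H-pyran-2,6-diyl)–C20H(CH3)–C21H(O)–C22H2–C23H3. Target: 8R,9R,10R,11R,12E,14S,20S,21S.

## Route

Step 1
Reactants: 1 pentan-3-one; 2 propanoic acid
Product: 5 2,6-diethyl-3,5-dimethyl-4H-pyran-4-one, via diketone 3 (not isolated), via triketone 4 (not isolated)
Conditions: EtCO2H (3 equiv), polyphosphoric acid, 110 °C
Reagents that add atoms: propanoic acid, second equivalent CCC(=O)O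
Why: Two molecules of propanoic acid C-acylate the ketone in turn (the first gives 3, the second gives 4) and cyclodehydration of the 1,3,5-triketone closes the ring, which is the classical polyphosphoric acid synthesis of tetra-alkyl 4-pyranones and leaves no stereocentre.

Step 2
Reactants: 5 2,6-diethyl-3,5-dimethyl-4H-pyran-4-one
Product: 6 tert-butyl{[(2Z)-6-ethyl-2-ethylidene-3,5-dimethyl-2H-pyran-4-yl]oxy}dimethylsilane
Conditions: TBSOTf (1.1 equiv), Et3N (1.5 equiv), CH2Cl2, 0 °C; pentane extraction, used at once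
Reagents that add atoms: tert-butyldimethylsilyl trifluoromethanesulfonate CC(C)(C)[Si](C)(C)OS(=O)(=O)C(F)(F)F
Why: Soft enolisation, in which carbonyl O-silylation makes the 2-ethyl CH2 acidic enough for Et3N (pyrylium anhydrobase formation), gives the Z-ethylidene isomer because it avoids allylic strain with the C3 methyl group.

Step 3
Reactants: 6 silyl dienol ether; 7 propanal
Product: 8 2-ethyl-6-[(2S,3S)-3-hydroxypentan-2-yl]-3,5-dimethyl-4H-pyran-4-one
Conditions: SiCl4 (1.1 equiv), (R,R)-bisphosphoramide (5 mol %), DTBMP (10 mol %), CH2Cl2, −78 °C; sat. aq. NaHCO3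
Reagents that add atoms: none
Why: Proposed new method: a Lewis-base-catalysed, SiCl4-mediated vinylogous Mukaiyama aldol of a pyranone-derived 2-alkylidene-4-silyloxy-2H-pyran, in which the chiral phosphoramide-bound SiCl3 cation activates propanal and the exocyclic ethylidene carbon (the only unhindered terminus, whose attack restores the 4-pyranone while chloride removes the silyl group as TBSCl) adds to the Re face through an open antiperiplanar transition state to set C20 and C21 as the anti (S,S) pair; the closest known reactions are the Denmark-type phosphoramide/SiCl4 vinylogous aldol of ester- and amide-derived γ-methyl silyl dienolates (anti-selective) and the non-selective lithium lateral aldol of 2-ethyl-4-pyranones.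

Step 4
Reactants: 8 aldol
Product: 10 tert-butyl{[(2Z)-6-[(2S,3S)-3-(tert-butyldimethylsilyloxy)pentan-2-yl]-2-ethylidene-3,5-dimethyl-2H-pyran-4-yl]oxy}dimethylsilane, via TBS ether 9 (not isolated)
Conditions: TBSOTf (2.3 equiv), Et3N (3 equiv), CH2Cl2, −78 to 0 °C; pentane extraction, used at once
Reagents that add atoms: tert-butyldimethylsilyl trifluoromethanesulfonate CC(C)(C)[Si](C)(C)OS(=O)(=O)C(F)(F)F
Why: The alcohol is silylated first (9) and the second equivalent soft-enolises the remaining, less hindered ethyl CH2 rather than the branched C20–H, so C20 and C21 are untouched.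

Step 5
Reactants: 10 bis-silyl dienol ether; 11 (E)-3-ethoxy-2-methylprop-2-enal
Product: 13 (2E,4S)-4-{6-[(2S,3S)-3-(tert-butyldimethylsilyloxy)pentan-2-yl]-3,5-dimethyl-4-oxo-4H-pyran-2-yl}-2-methylpent-2-enal, via hydroxy enol ether 12 (not isolated)
Conditions: SiCl4 (1.1 equiv), (R,R)-bisphosphoramide (5 mol %), DTBMP (10 mol %), CH2Cl2, −78 °C; sat. aq. NaHCO3; then 0.5 M aq. HCl, THF, 0 °C, 15 min
Reagents that add atoms: water O
Why: Proposed new method: second use of the pyranylidene vinylogous Mukaiyama aldol, now on a vinylogous formate, where catalyst-controlled Re-face 1,2-addition with anti topicity fixes C14 as S and the γ-ethoxy allylic alcohol 12 then loses ethanol on mild acid (allylic transposition and hydrolysis to the thermodynamic E-enal) so that only C14 survives; the closest known reaction types are the Denmark-type vinylogous aldol and the addition–hydrolysis of carbon nucleophiles to 3-alkoxyacroleins.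

Step 6
Reactants: 14 methyl propanoate
Product: 15 (E)-tert-butyl[(1-methoxyprop-1-en-1-yl)oxy]dimethylsilane
Conditions: LiN(i-Pr)2 (commercial solution, 1.05 equiv), THF, −78 °C; TBSCl, DMPU, −78 °C to rt; distil
Reagents that add atoms: tert-butyl(chloro)dimethylsilane CC(C)(C)[Si](C)(C)Cl
Why: Kinetic ester enolisation (Ireland conditions) and O-silylation give the E silyl ketene acetal, whose geometry is not critical because the following aldol is stereoconvergent.

Step 7
Reactants: 13 enal; 15 silyl ketene acetal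
Product: 16 methyl (2S,3R,4E,6S)-6-{6-[(2S,3S)-3-(tert-butyldimethylsilyloxy)pentan-2-yl]-3,5-dimethyl-4-oxo-4H-pyran-2-yl}-3-hydroxy-2,4-dimethylhept-4-enoate
Conditions: SiCl4 (1.1 equiv), (R,R)-bisphosphoramide (5 mol %), CH2Cl2, −78 °C, no amine additive; cold sat. aq. NaHCO3
Reagents that add atoms: none
Why: This is the Denmark-type Lewis-base-catalysed SiCl4 Mukaiyama aldol, established for propanoate silyl ketene acetals with α-branched enals, whose open transition state gives the anti aldol while the (R,R)-catalyst directs Re-face attack, setting C11 as R and C10 as required.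

Step 8
Reactants: 16 β-hydroxy ester
Product: 17 methyl (2S,3R,4E,6S)-6-{6-[(2S,3S)-3-(tert-butyldimethylsilyloxy)pentan-2-yl]-3,5-dimethyl-4-oxo-4H-pyran-2-yl}-2,4-dimethyl-3-(triethylsilyloxy)hept-4-enoate
Conditions: TESCl, imidazole, DMF, 0 °C to rt
Reagents that add atoms: chlorotriethylsilane CC[Si](Cl)(CC)CC
Why: Standard silylation of the secondary allylic alcohol with a base too weak to touch the lateral pyranone positions.

Step 9
Reactants: 17 silyl ether ester
Product: 18 (2R,3R,4E,6S)-6-{6-[(2S,3S)-3-(tert-butyldimethylsilyloxy)pentan-2-yl]-3,5-dimethyl-4-oxo-4H-pyran-2-yl}-2,4-dimethyl-3-(triethylsilyloxy)hept-4-en-1-ol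
Conditions: LiBH4, MeOH (1 equiv), THF, 0 °C
Reagents that add atoms: none
Why: LiBH4 reduces the methyl ester to the primary alcohol while the vinylogous-ester-like, fully substituted 4-pyranone carbonyl, the silyl ethers and the trisubstituted alkene are inert (the 2R descriptor is a priority change only).

Step 10
Reactants: 18 primary alcohol
Product: 19 (2S,3R,4E,6S)-6-{6-[(2S,3S)-3-(tert-butyldimethylsilyloxy)pentan-2-yl]-3,5-dimethyl-4-oxo-4H-pyran-2-yl}-2,4-dimethyl-3-(triethylsilyloxy)hept-4-enal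
Conditions: Dess–Martin periodinane, NaHCO3, CH2Cl2, 0 °C to rt; used at once
Reagents that add atoms: none
Why: Dess–Martin oxidation under buffered, non-basic conditions gives the α-methyl-β-silyloxy aldehyde without epimerisation at C10.

Step 11
Reactants: 19 aldehyde; 6 silyl dienol ether (second batch from step 2)
Product: 20 (8R,9R,10R,11R,12E,14S,20S,21S) bis-pyranone with 9-OH, 11-OSiEt3 and 21-OSi(t-Bu)Me2
Conditions: SiCl4 (1.2 equiv), (S,S)-bisphosphoramide (10 mol %), DTBMP (10 mol %), CH2Cl2, −78 to −60 °C; sat. aq. NaHCO3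
Reagents that add atoms: none
Why: Proposed new method: third use of the pyranylidene vinylogous Mukaiyama aldol, as a matched double-diastereoselective fragment coupling in which the (S,S)-catalyst directs Si-face attack, which is also the Felkin–Anh and 1,3-anti face of this 2,3-anti α-methyl-β-silyloxy aldehyde, while the open transition state gives the 8,9-anti pair, setting C8 and C9 as R,R; the closest known reaction type is the Denmark-type vinylogous aldol, and the substrate bias follows the merged 1,2/1,3-induction model for Mukaiyama aldols.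

Step 12
Reactants: 20 bis-pyranone alcohol
Product: 21 (8R,9R,10R,11R,12E,14S,20S,21S) bis-pyranone with 9-OAc, 11-OSiEt3 and 21-OSi(t-Bu)Me2
Conditions: Ac2O, DMAP (cat.), pyridine, CH2Cl2, 0 °C to rt
Reagents that add atoms: acetic anhydride CC(=O)OC(C)=O
Why: DMAP-catalysed acetylation of the only free hydroxyl group.

Step 13
Reactants: 21 acetate
Product: 22 (8R,9R,10S,11R,12E,14S,20S,21S) bis-pyranone with 9-OAc, 11-OH and 21-OSi(t-Bu)Me2
Conditions: HF·pyridine, pyridine, THF, 0 °C
Reagents that add atoms: none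
Why: Buffered HF·pyridine cleaves the triethylsilyl ether far faster than the hindered secondary tert-butyldimethylsilyl ether and leaves the acetate alone (the 10S descriptor is a priority change only).

Step 14
Reactants: 22 C11 alcohol
Product: 23 (8R,9R,10R,11R,12E,14S,20S,21S) bis-pyranone with 9-OAc, 11-OC(O)Et and 21-OSi(t-Bu)Me2
Conditions: (EtCO)2O, DMAP, Et3N, CH2Cl2, 0 °C to rt
Reagents that add atoms: propanoic anhydride CCC(=O)OC(=O)CC
Why: DMAP-catalysed acyl transfer to the only free hydroxyl group is faster than 1,3-acetyl migration.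

Step 15
Reactants: 23 silyl ether
Product: 24 CNP0265513.1, (8R,9R,10R,11R,12E,14S,20S,21S) bis-pyranone with 9-OAc, 11-OC(O)Et and 21-OH
Conditions: HF·pyridine, THF, rt
Reagents that add atoms: none
Why: Fluoride cleavage of the last silyl ether under mildly acidic conditions leaves both esters, the allylic propanoate and all stereocentres intact.

## Compound list

1 | pentan-3-one | CCC(=O)CC | starting material
2 | propanoic acid | CCC(=O)O | starting material
3 | 4-methylheptane-3,5-dione (not isolated) | CCC(=O)C(C)C(=O)CC | intermediate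
4 | 4,6-dimethylnonane-3,5,7-trione (not isolated) | CCC(=O)C(C)C(=O)C(C)C(=O)CC | intermediate
5 | 2,6-diethyl-3,5-dimethyl-4H-pyran-4-one | CCc1oc(CC)c(C)c(=O)c1C | intermediate
6 | tert-butyl{[(2Z)-6-ethyl-2-ethylidene-3,5-dimethyl-2H-pyran-4-yl]oxy}dimethylsilane | C/C=C1\OC(CC)=C(C)C(O[Si](C)(C)C(C)(C)C)=C1C | intermediate
7 | propanal | CCC=O | starting material
8 | 2-ethyl-6-[(2S,3S)-3-hydroxypentan-2-yl]-3,5-dimethyl-4H-pyran-4-one | CCc1oc([C@@H](C)[C@@H](O)CC)c(C)c(=O)c1C | intermediate
9 | 2-[(2S,3S)-3-(tert-butyldimethylsilyloxy)pentan-2-yl]-6-ethyl-3,5-dimethyl-4H-pyran-4-one (not isolated) | CCc1oc([C@@H](C)[C@@H](O[Si](C)(C)C(C)(C)C)CC)c(C)c(=O)c1C | intermediate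
10 | tert-butyl{[(2Z)-6-[(2S,3S)-3-(tert-butyldimethylsilyloxy)pentan-2-yl]-2-ethylidene-3,5-dimethyl-2H-pyran-4-yl]oxy}dimethylsilane | C/C=C1\OC([C@@H](C)[C@@H](O[Si](C)(C)C(C)(C)C)CC)=C(C)C(O[Si](C)(C)C(C)(C)C)=C1C | intermediate
11 | (E)-3-ethoxy-2-methylprop-2-enal | CCO/C=C(\C)C=O | starting material
12 | 2-[(2S,3S)-3-(tert-butyldimethylsilyloxy)pentan-2-yl]-6-[(2S,3R,4E)-5-ethoxy-3-hydroxy-4-methylpent-4-en-2-yl]-3,5-dimethyl-4H-pyran-4-one (not isolated) | CCO/C=C(\C)[C@H](O)[C@H](C)c1oc([C@@H](C)[C@@H](O[Si](C)(C)C(C)(C)C)CC)c(C)c(=O)c1C | intermediate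
13 | (2E,4S)-4-{6-[(2S,3S)-3-(tert-butyldimethylsilyloxy)pentan-2-yl]-3,5-dimethyl-4-oxo-4H-pyran-2-yl}-2-methylpent-2-enal | O=C/C(C)=C/[C@H](C)c1oc([C@@H](C)[C@@H](O[Si](C)(C)C(C)(C)C)CC)c(C)c(=O)c1C | intermediate
14 | methyl propanoate | CCC(=O)OC | starting material
15 | (E)-tert-butyl[(1-methoxyprop-1-en-1-yl)oxy]dimethylsilane | C/C=C(\OC)O[Si](C)(C)C(C)(C)C | intermediate
16 | methyl (2S,3R,4E,6S)-6-{6-[(2S,3S)-3-(tert-butyldimethylsilyloxy)pentan-2-yl]-3,5-dimethyl-4-oxo-4H-pyran-2-yl}-3-hydroxy-2,4-dimethylhept-4-enoate | COC(=O)[C@@H](C)[C@@H](O)/C(C)=C/[C@H](C)c1oc([C@@H](C)[C@@H](O[Si](C)(C)C(C)(C)C)CC)c(C)c(=O)c1C | intermediate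
17 | methyl (2S,3R,4E,6S)-6-{6-[(2S,3S)-3-(tert-butyldimethylsilyloxy)pentan-2-yl]-3,5-dimethyl-4-oxo-4H-pyran-2-yl}-2,4-dimethyl-3-(triethylsilyloxy)hept-4-enoate | COC(=O)[C@@H](C)[C@@H](O[Si](CC)(CC)CC)/C(C)=C/[C@H](C)c1oc([C@@H](C)[C@@H](O[Si](C)(C)C(C)(C)C)CC)c(C)c(=O)c1C | intermediate
18 | (2R,3R,4E,6S)-6-{6-[(2S,3S)-3-(tert-butyldimethylsilyloxy)pentan-2-yl]-3,5-dimethyl-4-oxo-4H-pyran-2-yl}-2,4-dimethyl-3-(triethylsilyloxy)hept-4-en-1-ol | OC[C@@H](C)[C@@H](O[Si](CC)(CC)CC)/C(C)=C/[C@H](C)c1oc([C@@H](C)[C@@H](O[Si](C)(C)C(C)(C)C)CC)c(C)c(=O)c1C | intermediate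
19 | (2S,3R,4E,6S)-6-{6-[(2S,3S)-3-(tert-butyldimethylsilyloxy)pentan-2-yl]-3,5-dimethyl-4-oxo-4H-pyran-2-yl}-2,4-dimethyl-3-(triethylsilyloxy)hept-4-enal | O=C[C@@H](C)[C@@H](O[Si](CC)(CC)CC)/C(C)=C/[C@H](C)c1oc([C@@H](C)[C@@H](O[Si](C)(C)C(C)(C)C)CC)c(C)c(=O)c1C | intermediate
20 | (8R,9R,10R,11R,12E,14S,20S,21S) bis-pyranone, 9-OH, 11-OSiEt3, 21-OSi(t-Bu)Me2 | CC[Si](CC)(CC)O[C@@H](/C(C)=C/[C@H](C)c1oc([C@@H](C)[C@@H](O[Si](C)(C)C(C)(C)C)CC)c(C)c(=O)c1C)[C@H](C)[C@@H](O)[C@@H](C)c1oc(CC)c(C)c(=O)c1C | intermediate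
21 | (8R,9R,10R,11R,12E,14S,20S,21S) bis-pyranone, 9-OAc, 11-OSiEt3, 21-OSi(t-Bu)Me2 | CC[Si](CC)(CC)O[C@@H](/C(C)=C/[C@H](C)c1oc([C@@H](C)[C@@H](O[Si](C)(C)C(C)(C)C)CC)c(C)c(=O)c1C)[C@H](C)[C@@H](OC(C)=O)[C@@H](C)c1oc(CC)c(C)c(=O)c1C | intermediate
22 | (8R,9R,10S,11R,12E,14S,20S,21S) bis-pyranone, 9-OAc, 11-OH, 21-OSi(t-Bu)Me2 | O[C@@H](/C(C)=C/[C@H](C)c1oc([C@@H](C)[C@@H](O[Si](C)(C)C(C)(C)C)CC)c(C)c(=O)c1C)[C@H](C)[C@@H](OC(C)=O)[C@@H](C)c1oc(CC)c(C)c(=O)c1C | intermediate
23 | (8R,9R,10R,11R,12E,14S,20S,21S) bis-pyranone, 9-OAc, 11-OC(O)Et, 21-OSi(t-Bu)Me2 | CCC(=O)O[C@@H](/C(C)=C/[C@H](C)c1oc([C@@H](C)[C@@H](O[Si](C)(C)C(C)(C)C)CC)c(C)c(=O)c1C)[C@H](C)[C@@H](OC(C)=O)[C@@H](C)c1oc(CC)c(C)c(=O)c1C | intermediate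
24 | CNP0265513.1: (2S,3E,5R,6R,7R,8R)-7-acetoxy-8-(6-ethyl-3,5-dimethyl-4-oxo-4H-pyran-2-yl)-2-{6-[(2S,3S)-3-hydroxypentan-2-yl]-3,5-dimethyl-4-oxo-4H-pyran-2-yl}-4,6-dimethylnon-3-en-5-yl propanoate | CCC(=O)O[C@@H](/C(C)=C/[C@H](C)c1oc([C@@H](C)[C@@H](O)CC)c(C)c(=O)c1C)[C@H](C)[C@@H](OC(C)=O)[C@@H](C)c1oc(CC)c(C)c(=O)c1C | target

## Step count and risks

Total step count: 15. Longest linear sequence: 14 (steps 1 to 5 and 7 to 15; step 6 is a one-step side branch).

Steps most likely to fail:

Step 3 (proposed new aldol with an enolisable aliphatic aldehyde). Propanal may be held back by the SiCl4/chloride system, the basic pyranone may open an uncatalysed background path, and anti selectivity or ee may be modest. The fallback sets out from 5 and comes back at 8. Pyranone 5 is laterally lithiated (LiN(SiMe3)2, THF, −78 °C) and C-acylated with N-methoxy-N-methylpropanamide to the racemic, configurationally labile keto-pyranone 2-ethyl-3,5-dimethyl-6-(3-oxopentan-2-yl)-4H-pyran-4-one F1. Asymmetric transfer hydrogenation under dynamic kinetic resolution (RuCl(TsDPEN)(p-cymene) of the appropriate hand, HCO2H/Et3N, rt) then reduces the rapidly epimerising ketone to the (20S,21S) anti alcohol 8, with any syn isomer removed by chromatography. The C–C bond is thus made without stereocontrol by known lithiation chemistry and both centres are set in a known reduction.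

Step 5 (proposed new aldol on a vinylogous formate; only C14 survives). The electrophile is deactivated, the enal product could react a second time, and C14 of the enal is acidic. The fallback sets out from 8 and comes back at 13. Alcohol 8 is silylated (TBSCl, imidazole, DMF) and 9 is isolated, lithiated at the ethyl CH2 (LiN(SiMe3)2, THF, −78 °C) and added to 11. The crude hydroxy enol ether adduct mixture F2 is treated with dilute HCl to give 13 and its C14-epimeric enal F3 (about 1:1), which are separated by preparative HPLC. F3 is re-equilibrated with a trace of DBU through its dienolate and recycled. C14 is then secured by separation and recycling of a labile centre instead of by a catalyst.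

Step 11 (proposed new aldol as fragment coupling with a hindered α-branched aldehyde). Conversion may be low and the C8/C9 anti preference is unproven. The fallback sets out from 19 (with 5) and comes back at 20. The lithium dienolate of 5 (LiN(SiMe3)2, THF, −78 °C) is added to 19; Felkin–Anh control from C10 sets C9, C8 forms with little selectivity, and 20 is separated by chromatography from its 8-epi aldol F4. This replaces the catalyst-controlled silyl dienol ether addition by substrate-controlled lithium aldol chemistry known for 2-ethyl-4-pyranones.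

Further compounds

F1 | step 3 | 2-ethyl-3,5-dimethyl-6-(3-oxopentan-2-yl)-4H-pyran-4-one (racemic) | CCC(=O)C(C)c1oc(CC)c(C)c(=O)c1C
F2 | step 5 | 2-[(2S,3S)-3-(tert-butyldimethylsilyloxy)pentan-2-yl]-6-[(4E)-5-ethoxy-3-hydroxy-4-methylpent-4-en-2-yl]-3,5-dimethyl-4H-pyran-4-one, mixture of C13/C14 isomers | CCO/C=C(\C)C(O)C(C)c1oc([C@@H](C)[C@@H](O[Si](C)(C)C(C)(C)C)CC)c(C)c(=O)c1C
F3 | step 5 | (2E,4R)-4-{6-[(2S,3S)-3-(tert-butyldimethylsilyloxy)pentan-2-yl]-3,5-dimethyl-4-oxo-4H-pyran-2-yl}-2-methylpent-2-enal | O=C/C(C)=C/[C@@H](C)c1oc([C@@H](C)[C@@H](O[Si](C)(C)C(C)(C)C)CC)c(C)c(=O)c1C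
F4 | step 11 | (8S,9R,10R,11R,12E,14S,20S,21S) bis-pyranone, 9-OH, 11-OSiEt3, 21-OSi(t-Bu)Me2 | CC[Si](CC)(CC)O[C@@H](/C(C)=C/[C@H](C)c1oc([C@@H](C)[C@@H](O[Si](C)(C)C(C)(C)C)CC)c(C)c(=O)c1C)[C@H](C)[C@@H](O)[C@H](C)c1oc(CC)c(C)c(=O)c1C
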